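## Retrosynthetic overview

1. Last step: the oxetane, the acetal carbon, the C(Me)–O carbon and the CHBr carbon are all made by one 4-exo bromoetherification of a spiro lactol onto the C(Me)=CH bond of a 2-bromocyclohexa-1,3-diene.
2. That diene comes from a 4-methylidenecyclohex-2-enone (1,6-hydride addition with enolate triflation, then triflate-to-bromide exchange); the carbocycle is cut at both bonds that flank its cis CH=CH unit.
3. Key disconnection: (Z)-Me3SnCH=CHSnMe3 (from acetylene) is stitched by a double Stille coupling between an acyl chloride carbon (later C–Br) and the enol triflate carbon of an acetyl group (later the oxetane C–Me).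
4. Enabling feature: in the six-membered ring the CH=CH pair (later CHBr–CH=) is the only part that bears hydrogen, and its two neighbours hang 1,4 from the vicinal quaternary pair CMe2–C(spiro). They can therefore be carried as a carboxyl and an acetyl group that cannot enolise into the ring and are held gauche.
5. Ring order: γ-lactone (from an (S)-epoxide; spiro carbon set by trans acylation of the lactone enolate) → carbocycle (key step) → lactol → oxetane.

Key step: step 10

Remark: the target SMILES is read as having the isopropenyl group trans to the oxetane on the tetrahydrofuran ring and Br at the CHBr carbon anti to the oxetane oxygen. The spiro intermediates are numbered as 2-oxaspiro[4.5]decanes: C1 lactone or lactol carbon, O2, C3 isopropenyl-bearing carbon, C5 spiro carbon, C6 CMe2, and C7 to C10 the carbons that end as C(Br)=CH–CHBr–C(Me)O.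

## Route

Step 1
Reactants: 1 tert-butyl 2-methylpropanoate; 2 methyl bromoacetate
Product: 3 1-tert-butyl 4-methyl 2,2-dimethylbutanedioate
Conditions: LiN(iPr)2, THF, −78 °C; then 2, −78 → 0 °C
Reagents that add atoms: none
Why: Enolate alkylation (SN2) of the fully substituted lithium ester enolate with the α-bromo ester should install the CMe2 carbon and leave two esters that can be told apart; no stereocentre is formed.

Step 2
Reactants: 3 1-tert-butyl 4-methyl 2,2-dimethylbutanedioate
Product: 4 4-tert-butoxy-3,3-dimethyl-4-oxobutanoic acid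
Conditions: LiOH (1.2 equiv), THF/H2O, 0 → 23 °C; then 1 M HCl
Reagents that add atoms: lithium hydroxide, [Li+].[OH-]
Why: Saponification should be selective because the methyl ester is unhindered whereas the tert-butyl ester on the quaternary carbon is inert to hydroxide; no stereocentre is formed.

Step 3
Reactants: 5 2-methylprop-2-enal
Product: 6 rac-2-(prop-1-en-2-yl)oxirane
Conditions: trimethylsulfonium iodide, NaH, DMSO/THF, 0 °C; distillation
Reagents that add atoms: trimethylsulfonium iodide, C[S+](C)C.[I-]
Why: Corey–Chaykovsky epoxidation, in which dimethylsulfonium methylide adds 1,2 to the enal and closes the oxirane, should give the racemic epoxide.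

Step 4
Reactants: 6 rac-2-(prop-1-en-2-yl)oxirane
Product: 7 (S)-2-(prop-1-en-2-yl)oxirane
Conditions: (S,S)-(salen)Co(OAc) (0.5 mol%), H2O (0.55 equiv), neat, 0 → 23 °C; distillation
Reagents that add atoms: none
Why: Hydrolytic kinetic resolution: the (S,S) catalyst is expected, by analogy with other terminal epoxides, to hydrolyse the (R)-epoxide at its CH2 terminus and leave the (S)-epoxide, which is the only source of absolute configuration in the route.

Step 5
Reactants: 4 4-tert-butoxy-3,3-dimethyl-4-oxobutanoic acid; 7 (S)-2-(prop-1-en-2-yl)oxirane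
Product: 9 tert-butyl 2-methyl-2-[(5R)-2-oxo-5-(prop-1-en-2-yl)oxolan-3-yl]propanoate (both C3 epimers), via hydroxy acid 8 (not isolated)
Conditions: LiN(iPr)2 (2.2 equiv), THF, −78 → 0 °C; 7, 0 → 40 °C; 1 M HCl; then pyridinium p-toluenesulfonate (cat.), toluene, 40 °C
Reagents that add atoms: none
Why: Epoxide opening by the carboxylic acid dianion at the unhindered CH2 terminus (SN2, no Lewis acid, so the allylic carbon keeps its configuration and becomes C5 R), then lactonisation of the γ-hydroxy acid; C3 forms as a mixture that step 6 erases.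

Step 6
Reactants: 9 tert-butyl 2-methyl-2-[(5R)-2-oxo-5-(prop-1-en-2-yl)oxolan-3-yl]propanoate
Product: 10 tert-butyl 2-[(3S,5R)-3-acetyl-2-oxo-5-(prop-1-en-2-yl)oxolan-3-yl]-2-methylpropanoate
Conditions: LiN(iPr)2, THF, −78 °C; acetyl chloride, −78 °C
Reagents that add atoms: acetyl chloride, CC(Cl)=O
Why: Claisen-type C-acylation of the lithium lactone enolate: the electrophile should approach the planar enolate anti to the C5 isopropenyl group, so the new quaternary C3 (S) carries acetyl trans and the CMe2 arm cis to isopropenyl.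

Step 7
Reactants: 10 tert-butyl 2-[(3S,5R)-3-acetyl-2-oxo-5-(prop-1-en-2-yl)oxolan-3-yl]-2-methylpropanoate
Product: 11 tert-butyl 2-methyl-2-[(3S,5R)-2-oxo-5-(prop-1-en-2-yl)-3-{1-[(trifluoromethanesulfonyl)oxy]ethenyl}oxolan-3-yl]propanoate
Conditions: KN(SiMe3)2, THF, −78 °C; PhNTf2, −78 → −40 °C
Reagents that add atoms: N-phenylbis(trifluoromethanesulfonimide), FC(F)(F)S(=O)(=O)N(c1ccccc1)S(=O)(=O)C(F)(F)F
Why: Enol triflate formation: the acetyl CH3 is the only enolisable position, and the low temperature together with the hindered tert-butyl ester should prevent Dieckmann-type attack of the enolate on that ester.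

Step 8
Reactants: 11 tert-butyl 2-methyl-2-[(3S,5R)-2-oxo-5-(prop-1-en-2-yl)-3-{1-[(trifluoromethanesulfonyl)oxy]ethenyl}oxolan-3-yl]propanoate
Product: 12 2-methyl-2-[(3S,5R)-2-oxo-5-(prop-1-en-2-yl)-3-{1-[(trifluoromethanesulfonyl)oxy]ethenyl}oxolan-3-yl]propanoic acid
Conditions: 85% aq. H3PO4, toluene, 23 °C
Reagents that add atoms: none
Why: Acid-mediated tert-butyl ester cleavage by alkyl–oxygen fission (E1 loss of 2-methylpropene) under conditions mild enough for the enol triflate, the lactone and the isopropenyl group.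

Step 9
Reactants: 13 ethyne; 14 hexamethyldistannane
Product: 15 (Z)-1,2-bis(trimethylstannyl)ethene
Conditions: Pd(PPh3)4 (2 mol%), 1,4-dioxane, ethyne (1 atm), 60 °C
Reagents that add atoms: none
Why: Palladium-catalysed syn 1,2-distannylation of the alkyne (oxidative addition of the Sn–Sn bond, syn insertion, reductive elimination) should give only the Z alkene, which is the two-carbon unit of the key step.

Step 10
Reactants: 12 2-methyl-2-[(3S,5R)-2-oxo-5-(prop-1-en-2-yl)-3-{1-[(trifluoromethanesulfonyl)oxy]ethenyl}oxolan-3-yl]propanoic acid; 15 (Z)-1,2-bis(trimethylstannyl)ethene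
Product: 18 (3R,5R)-6,6-dimethyl-10-methylidene-3-(prop-1-en-2-yl)-2-oxaspiro[4.5]dec-8-ene-1,7-dione, via acid chloride 16 (not isolated), via Z-stannyl enone 17 (not isolated)
Conditions: 1-chloro-N,N,2-trimethylprop-1-en-1-amine (1.1 equiv), CH2Cl2, 23 °C, evaporation; then 15 (1.05 equiv), Pd(PPh3)4 (10 mol%), CuCl (20 mol%), LiCl (3 equiv), THF, 0.005 M, 23 → 65 °C
Reagents that add atoms: none
Why: The acid is turned in the flask into acid chloride 16, to which zerovalent palladium adds first; transfer of one vinyl carbon of 15 from tin to palladium and reductive elimination give the Z β-stannyl enone 17 (first new bond, acyl carbon to vinylene carbon), then oxidative addition into the enol triflate and an intramolecular tin-to-palladium transfer with reductive elimination join the second vinylene carbon to the triflate-bearing carbon (second new bond). The closest known reaction type is the ring-forming double Stille stitching of a bis-electrophile with a 1,2-distannylethene, built from the Stille ketone synthesis with acid chlorides and the Stille coupling of enol triflates. The six-membered carbocycle closes by C(sp2)–C(sp2) reductive elimination from a seven-membered palladacycle, and the lactone already present makes the product a spirocycle. No stereocentre is created; the only stereo-element formed, the cis ring alkene, is carried in from 15 and should be kept because the O→Sn contact of 17 holds the Z geometry. The step needs chemoselectivity (acid chloride before triflate, secured by the much faster oxidative addition of the acid chloride at 23 °C) and ring closure instead of oligomerisation (secured by one equivalent of 15, high dilution and the CMe2–quaternary pair that holds the two arms gauche).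

Step 11
Reactants: 18 (3R,5R)-6,6-dimethyl-10-methylidene-3-(prop-1-en-2-yl)-2-oxaspiro[4.5]dec-8-ene-1,7-dione
Product: 19 (3R,5R)-6,6,10-trimethyl-1-oxo-3-(prop-1-en-2-yl)-2-oxaspiro[4.5]deca-7,9-dien-7-yl trifluoromethanesulfonate
Conditions: LiBH(s-Bu)3 (1.05 equiv), THF, −78 °C; then PhNTf2, −78 → 0 °C
Reagents that add atoms: N-phenylbis(trifluoromethanesulfonimide), FC(F)(F)S(=O)(=O)N(c1ccccc1)S(=O)(=O)C(F)(F)F
Why: Conjugate 1,6-hydride addition with enolate trapping: the bulky hydride should attack the unhindered exocyclic methylene of the linear dienone (making the C10 methyl group) and the fully conjugated lithium dienolate is O-sulfonylated; no stereocentre is formed.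

Step 12
Reactants: 19 (3R,5R)-6,6,10-trimethyl-1-oxo-3-(prop-1-en-2-yl)-2-oxaspiro[4.5]deca-7,9-dien-7-yl trifluoromethanesulfonate
Product: 20 (3R,5R)-7-bromo-6,6,10-trimethyl-3-(prop-1-en-2-yl)-2-oxaspiro[4.5]deca-7,9-dien-1-one
Conditions: Ni(cod)2 (10 mol%), LiBr (2 equiv), DMA/THF 1:3, 23 °C
Reagents that add atoms: lithium bromide, [Li+].[Br-]
Why: Nickel-catalysed halide exchange of an enol triflate (oxidative addition of zerovalent nickel, triflate/bromide exchange, C–Br reductive elimination) should give the dienyl bromide with both double bonds in place.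

Step 13
Reactants: 20 (3R,5R)-7-bromo-6,6,10-trimethyl-3-(prop-1-en-2-yl)-2-oxaspiro[4.5]deca-7,9-dien-1-one
Product: 21 (3R,5R)-7-bromo-6,6,10-trimethyl-3-(prop-1-en-2-yl)-2-oxaspiro[4.5]deca-7,9-dien-1-ol (both C1 epimers)
Conditions: i-Bu2AlH (1.1 equiv), CH2Cl2, −78 °C; aq. potassium sodium tartrate
Reagents that add atoms: none
Why: Partial reduction of the γ-lactone by the aluminium hydride at −78 °C should stop at the aluminium lactolate and give the lactol, whose two epimers interconvert by ring–chain tautomerism, without touching the bromodiene.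

Step 14
Reactants: 21 (3R,5R)-7-bromo-6,6,10-trimethyl-3-(prop-1-en-2-yl)-2-oxaspiro[4.5]deca-7,9-dien-1-ol
Product: 22 CNP0141320.1
Conditions: N-bromosuccinimide (1.0 equiv), 4 Å molecular sieves, CH2Cl2, −78 → −20 °C
Reagents that add atoms: N-bromosuccinimide, O=C1CCC(=O)N1Br
Why: 4-exo bromoetherification (the kinetic mode known from halolactonisation of cyclohex-2-ene-1-carboxylic acids to β-lactones and from oxetane-forming halo-etherification of homoallylic alcohols): bromine should add to C9 of the electron-rich trisubstituted C9=C10 bond while the lactol oxygen, held on the C1 side of the spiro carbon, opens the bromonium ion at the tertiary C10 from the opposite face, so the spiro centre sets the cis-fused acetal carbon, C10 (C–O) and C9 (Br anti to O).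

## Compound list

1 | tert-butyl 2-methylpropanoate | CC(C)C(=O)OC(C)(C)C | starting material
2 | methyl bromoacetate | COC(=O)CBr | starting material
3 | 1-tert-butyl 4-methyl 2,2-dimethylbutanedioate | COC(=O)CC(C)(C)C(=O)OC(C)(C)C | intermediate
4 | 4-tert-butoxy-3,3-dimethyl-4-oxobutanoic acid | OC(=O)CC(C)(C)C(=O)OC(C)(C)C | intermediate
5 | 2-methylprop-2-enal (methacrolein) | CC(=C)C=O | starting material
6 | rac-2-(prop-1-en-2-yl)oxirane | CC(=C)C1CO1 | intermediate
7 | (S)-2-(prop-1-en-2-yl)oxirane | C=C(C)[C@H]1CO1 | intermediate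
8 | (4R)-2-(1-tert-butoxy-2-methyl-1-oxopropan-2-yl)-4-hydroxy-5-methylhex-5-enoic acid (both C2 epimers) | C=C(C)[C@H](O)CC(C(C)(C)C(=O)OC(C)(C)C)C(O)=O | intermediate
9 | tert-butyl 2-methyl-2-[(5R)-2-oxo-5-(prop-1-en-2-yl)oxolan-3-yl]propanoate (both C3 epimers) | C=C(C)[C@H]1CC(C(C)(C)C(=O)OC(C)(C)C)C(=O)O1 | intermediate
10 | tert-butyl 2-[(3S,5R)-3-acetyl-2-oxo-5-(prop-1-en-2-yl)oxolan-3-yl]-2-methylpropanoate | C=C(C)[C@H]1C[C@@](C(C)=O)(C(C)(C)C(=O)OC(C)(C)C)C(=O)O1 | intermediate
11 | tert-butyl 2-methyl-2-[(3S,5R)-2-oxo-5-(prop-1-en-2-yl)-3-{1-[(trifluoromethanesulfonyl)oxy]ethenyl}oxolan-3-yl]propanoate | C=C(C)[C@H]1C[C@@](C(=C)OS(=O)(=O)C(F)(F)F)(C(C)(C)C(=O)OC(C)(C)C)C(=O)O1 | intermediate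
12 | 2-methyl-2-[(3S,5R)-2-oxo-5-(prop-1-en-2-yl)-3-{1-[(trifluoromethanesulfonyl)oxy]ethenyl}oxolan-3-yl]propanoic acid | C=C(C)[C@H]1C[C@@](C(=C)OS(=O)(=O)C(F)(F)F)(C(C)(C)C(O)=O)C(=O)O1 | intermediate
13 | ethyne (acetylene) | C#C | starting material
14 | hexamethyldistannane | C[Sn](C)(C)[Sn](C)(C)C | starting material
15 | (Z)-1,2-bis(trimethylstannyl)ethene | C[Sn](C)(C)/C=C\[Sn](C)(C)C | intermediate
16 | 2-methyl-2-[(3S,5R)-2-oxo-5-(prop-1-en-2-yl)-3-{1-[(trifluoromethanesulfonyl)oxy]ethenyl}oxolan-3-yl]propanoyl chloride | C=C(C)[C@H]1C[C@@](C(=C)OS(=O)(=O)C(F)(F)F)(C(C)(C)C(Cl)=O)C(=O)O1 | intermediate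
17 | 1-{(3S,5R)-3-[(4Z)-2-methyl-3-oxo-5-(trimethylstannyl)pent-4-en-2-yl]-2-oxo-5-(prop-1-en-2-yl)oxolan-3-yl}ethenyl trifluoromethanesulfonate | C=C(C)[C@H]1C[C@@](C(=C)OS(=O)(=O)C(F)(F)F)(C(C)(C)C(=O)/C=C\[Sn](C)(C)C)C(=O)O1 | intermediate
18 | (3R,5R)-6,6-dimethyl-10-methylidene-3-(prop-1-en-2-yl)-2-oxaspiro[4.5]dec-8-ene-1,7-dione | C=C(C)[C@H]1C[C@@]2(C(=O)O1)C(=C)C=CC(=O)C2(C)C | intermediate
19 | (3R,5R)-6,6,10-trimethyl-1-oxo-3-(prop-1-en-2-yl)-2-oxaspiro[4.5]deca-7,9-dien-7-yl trifluoromethanesulfonate | C=C(C)[C@H]1C[C@@]2(C(=O)O1)C(C)=CC=C(OS(=O)(=O)C(F)(F)F)C2(C)C | intermediate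
20 | (3R,5R)-7-bromo-6,6,10-trimethyl-3-(prop-1-en-2-yl)-2-oxaspiro[4.5]deca-7,9-dien-1-one | C=C(C)[C@H]1C[C@@]2(C(=O)O1)C(C)=CC=C(Br)C2(C)C | intermediate
21 | (3R,5R)-7-bromo-6,6,10-trimethyl-3-(prop-1-en-2-yl)-2-oxaspiro[4.5]deca-7,9-dien-1-ol (both C1 epimers) | C=C(C)[C@H]1C[C@@]2(C(O)O1)C(C)=CC=C(Br)C2(C)C | intermediate
22 | CNP0141320.1: the dibromo cyclohexene carrying the fused oxetane–tetrahydrofuran acetal, configuration as in the SMILES | C=C(C)[C@H]1C[C@@]23[C@@H](O1)O[C@]2(C)[C@@H](Br)C=C(Br)C3(C)C | target

## Step count and risks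

Total step count: 14. Longest linear sequence: 11 steps (steps 1, 2, 5, 6, 7, 8, 10, 11, 12, 13, 14).

Three steps most likely to fail:

Step 10 (key step). After the first, acyl coupling the ring-closing tin-to-palladium transfer onto the hindered vinylpalladium may be outrun by coupling with a second stannane, by protodestannylation or by Z-to-E isomerisation of the stannyl enone. The fallback sets out from 11 and comes back at 19, and closes the ring by olefin metathesis instead of tin stitching. Me2CuLi (THF, −20 °C) should replace the triflate of 11 by methyl and give the bis-isopropenyl lactone ester F1. 85% aqueous H3PO4 should give the acid F2. 1-Chloro-N,N,2-trimethylprop-1-en-1-amine should give the acid chloride F3, which with allyltributylstannane and Pd(PPh3)4 (Stille ketone synthesis) should give the allyl ketone F4. Ring-closing metathesis with the second-generation Grubbs catalyst, RuCl2(=CHPh)(PCy3)(1,3-dimesitylimidazolidin-2-ylidene), between the allyl group and the isopropenyl group on the quaternary carbon should give the β,γ-unsaturated spiro ketone F5. KN(SiMe3)2 followed by PhNTf2 should then give 19.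

Step 14. The lactol oxygen may open the bromonium ion at C9 (5-endo, giving a bridged tetrahydrofuran) instead of at C10, or bromine may attack the isopropenyl group. The fallback sets out from 20 and comes back at 22; it installs C10–O and C9–Br intermolecularly and closes the oxetane afterwards at the acetal carbon. N-Bromosuccinimide in THF/water should give the trans bromohydrin lactone F6, because water opens the bromonium ion at the tertiary C10. The facial selectivity of this step is not secured, so the isomer with the hydroxyl on the face of the lactone carbonyl would have to be separated. i-Bu2AlH (CH2Cl2, −78 °C) should give the bromohydrin lactol F7. Dehydrative acetalisation (Ph2SO, (CF3SO2)2O, 2,4,6-tri-tert-butylpyrimidine, CH2Cl2, −78 → −40 °C), in which the tertiary C10 hydroxyl displaces the activated anomeric oxygen, should give 22.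

Step 11. The hydride may be delivered to C9 (1,4-addition) or to a carbonyl group instead of to the exocyclic methylene. The fallback sets out from 18 and comes back at 19. Hydrosilylation with Et3SiH and (Ph3P)3RhCl (benzene, 50 °C), which puts silicon on oxygen and hydrogen on the terminal carbon of the oxapentadienyl rhodium intermediate, should give the triethylsilyl dienol ether F8. CsF and PhNTf2 (DME, 23 °C) should convert it into 19.

## Further compounds

F1 | step 10 | tert-butyl 2-methyl-2-[(3R,5R)-2-oxo-3,5-di(prop-1-en-2-yl)oxolan-3-yl]propanoate | C=C(C)[C@H]1C[C@@](C(C)=C)(C(C)(C)C(=O)OC(C)(C)C)C(=O)O1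
F2 | step 10 | 2-methyl-2-[(3R,5R)-2-oxo-3,5-di(prop-1-en-2-yl)oxolan-3-yl]propanoic acid | C=C(C)[C@H]1C[C@@](C(C)=C)(C(C)(C)C(O)=O)C(=O)O1
F3 | step 10 | 2-methyl-2-[(3R,5R)-2-oxo-3,5-di(prop-1-en-2-yl)oxolan-3-yl]propanoyl chloride | C=C(C)[C@H]1C[C@@](C(C)=C)(C(C)(C)C(Cl)=O)C(=O)O1
F4 | step 10 | (3R,5R)-3-(2-methyl-3-oxohex-5-en-2-yl)-3,5-di(prop-1-en-2-yl)oxolan-2-one | C=C(C)[C@H]1C[C@@](C(C)=C)(C(C)(C)C(=O)CC=C)C(=O)O1
F5 | step 10 | (3R,5R)-6,6,10-trimethyl-3-(prop-1-en-2-yl)-2-oxaspiro[4.5]dec-9-ene-1,7-dione | C=C(C)[C@H]1C[C@@]2(C(=O)O1)C(C)=CCC(=O)C2(C)C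
F6 | step 14 | 7,9-dibromo-10-hydroxy-6,6,10-trimethyl-3-(prop-1-en-2-yl)-2-oxaspiro[4.5]dec-7-en-1-one, hydroxyl on the C1 face and Br anti to it | C=C(C)[C@H]1C[C@@]2(C(=O)O1)[C@@](O)(C)[C@@H](Br)C=C(Br)C2(C)C
F7 | step 14 | 7,9-dibromo-6,6,10-trimethyl-3-(prop-1-en-2-yl)-2-oxaspiro[4.5]dec-7-ene-1,10-diol, both C1 epimers | C=C(C)[C@H]1C[C@@]2(C(O)O1)[C@@](O)(C)[C@@H](Br)C=C(Br)C2(C)C
F8 | step 11 | (3R,5R)-6,6,10-trimethyl-3-(prop-1-en-2-yl)-7-[(triethylsilyl)oxy]-2-oxaspiro[4.5]deca-7,9-dien-1-one | C=C(C)[C@H]1C[C@@]2(C(=O)O1)C(C)=CC=C(O[Si](CC)(CC)CC)C2(C)C
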